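**Retrosynthetic overview**

1. The target is cut between the exocyclic vinylic CH carbon of the 5-ylidene furan-2(5H)-one (acyl tetronate) ring and the adjacent methyl-bearing stereocentre. The last step is a stereoretentive palladium-catalysed Negishi union of the complete (E)-iodomethylidene acyl tetronate with the complete C21 furanoterpenoid secondary alkylzinc, and it gives the target directly.
2. Enabling feature: in the enol-lactone array O1–C5(=CH–)–C4 of the furanone ring the exocyclic CH substituent is trans to ring oxygen O1 and cis to the acyloxy carbon C4. That is the outcome of an anti addition of a carboxylate oxygen and iodine across a terminal alkyne, so this CH carbon can carry iodine with the required geometry. The neighbouring stereocentre bears only H, CH3 and CH2, so it can be carried as a configurationally stable secondary carbon–zinc centre.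
3. Electrophile: methyl 2-methyl-3-oxobutanoate → (E)-enol ether → γ-bromide → aldehyde → enyne → acid → 5-exo-dig anti-iodolactonisation (the only ring-forming step) → O-demethylation → O-acylation with 15-methylhexadecanoic acid.
4. Nucleophile: geranyl acetate is oxidised at C8 and extended at both allylic ends by copper-catalysed Grignard couplings, first with the chiral-pool C4 unit from (R)-butane-1,3-diol, then with the 3-furylmethyl unit; the (R)-alcohol is inverted to the (S)-iodide.
5. Ring order: the furan is present from the start (furan-3-ylmethanol, not built); the furanone ring is closed in step 18; the key coupling follows in step 21.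

Key step: step 21

Assumption: the exocyclic alkene is taken exactly as drawn, side chain cis to C4 and trans to the ring oxygen, i.e. (E), with an (S) stereocentre and two (E) chain alkenes; because this (E) ylidene is the less stable isomer, the geometry is set by an anti addition and only stereoretentive steps follow.

**Route**

Step 1
Reactants: 1 (R)-butane-1,3-diol
Product: 2 (R)-3-hydroxybutyl 4-methylbenzenesulfonate
Conditions: TsCl (1.0 equiv), Et3N, CH2Cl2, −20 °C
Reagents that add atoms: 4-methylbenzenesulfonyl chloride, Cc1ccc(cc1)S(Cl)(=O)=O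
Why: Kinetically selective sulfonylation of the less hindered primary hydroxyl of the 1,3-diol; the (R) carbinol centre is not touched.

Step 2
Reactants: 2 (R)-3-hydroxybutyl 4-methylbenzenesulfonate
Product: 3 (R)-3-[(tert-butyldimethylsilyl)oxy]butyl 4-methylbenzenesulfonate
Conditions: TBSCl, imidazole, DMF, 0 °C to rt
Reagents that add atoms: tert-butyldimethylsilyl chloride, CC(C)(C)[Si](C)(C)Cl
Why: Imidazole-promoted silylation masks the secondary alcohol for the later Grignard chemistry without changing the stereocentre.

Step 3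
Reactants: 3 (R)-3-[(tert-butyldimethylsilyl)oxy]butyl 4-methylbenzenesulfonate
Product: 4 (R)-(4-bromobutan-2-yloxy)(tert-butyl)dimethylsilane
Conditions: LiBr, acetone, reflux
Reagents that add atoms: lithium bromide, [Li+].[Br-]
Why: Finkelstein-type SN2 displacement of the primary tosylate by bromide gives the halide needed for magnesium insertion.

Step 4
Reactants: 5 geranyl acetate
Product: 6 (2E,6E)-8-hydroxy-3,7-dimethylocta-2,6-dien-1-yl acetate
Conditions: SeO2 (cat.), tBuOOH, salicylic acid (cat.), CH2Cl2, rt
Reagents that add atoms: tert-butyl hydroperoxide (terminal oxygen source, delivered through SeO2), CC(C)(C)OO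
Why: Riley allylic oxidation (ene reaction, then [2,3]-sigmatropic shift) attacks the electron-richer terminal alkene at its (E)-methyl group, the alkene next to the acetate being deactivated, so the hydroxymethyl group ends trans to the chain.

Step 5
Reactants: 6 (2E,6E)-8-hydroxy-3,7-dimethylocta-2,6-dien-1-yl acetate
Product: 7 (2E,6E)-8-bromo-3,7-dimethylocta-2,6-dien-1-yl acetate
Conditions: CBr4, PPh3, CH2Cl2, 0 °C
Reagents that add atoms: tetrabromomethane, BrC(Br)(Br)Br
Why: Appel bromination converts the primary allylic alcohol into the bromide by SN2 without allylic transposition and leaves the acetate alone.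

Step 6
Reactants: 4 (R)-(4-bromobutan-2-yloxy)(tert-butyl)dimethylsilane, 7 (2E,6E)-8-bromo-3,7-dimethylocta-2,6-dien-1-yl acetate
Product: 9 (2E,6E,11R)-11-[(tert-butyldimethylsilyl)oxy]-3,7-dimethyldodeca-2,6-dien-1-yl acetate, via Grignard reagent 8 (not isolated)
Conditions: 4, Mg, THF, rt; then 7, Li2CuCl4 (5 mol%), THF, −78 to −20 °C
Reagents that add atoms: none
Why: Copper-catalysed Grignard cross-coupling (Kochi–Schlosser type) in THF at low temperature should substitute the primary allylic bromide at its α-carbon with retention of the (E) alkene, much faster than any reaction at the allylic acetate; the stereocentre is remote from the reacting carbon.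

Step 7
Reactants: 9 (2E,6E,11R)-11-[(tert-butyldimethylsilyl)oxy]-3,7-dimethyldodeca-2,6-dien-1-yl acetate
Product: 10 (2E,6E,11R)-11-[(tert-butyldimethylsilyl)oxy]-3,7-dimethyldodeca-2,6-dien-1-ol
Conditions: K2CO3 (cat.), MeOH, rt
Reagents that add atoms: none
Why: Zemplén-type base-catalysed transesterification removes the acetate and does not touch the silyl ether.

Step 8
Reactants: 10 (2E,6E,11R)-11-[(tert-butyldimethylsilyl)oxy]-3,7-dimethyldodeca-2,6-dien-1-ol
Product: 11 tert-butyl{[(2R,6E,10E)-12-chloro-6,10-dimethyldodeca-6,10-dien-2-yl]oxy}dimethylsilane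
Conditions: NCS, Me2S, CH2Cl2, −30 to 0 °C
Reagents that add atoms: N-chlorosuccinimide, O=C1CCC(=O)N1Cl
Why: Corey–Kim chlorination (alkoxysulfonium, then SN2 by chloride) converts primary allylic alcohols into chlorides without allylic rearrangement or loss of (E) geometry and tolerates the silyl ether.

Step 9
Reactants: 12 furan-3-ylmethanol
Product: 13 3-(chloromethyl)furan
Conditions: SOCl2, pyridine, Et2O, 0 °C; used at once
Reagents that add atoms: thionyl chloride, ClS(Cl)=O
Why: Pyridine-buffered chlorodehydroxylation gives the 3-furylmethyl chloride, which ionises far less readily than the 2-furyl isomer and survives long enough for immediate use.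

Step 10
Reactants: 13 3-(chloromethyl)furan, 11 tert-butyl{[(2R,6E,10E)-12-chloro-6,10-dimethyldodeca-6,10-dien-2-yl]oxy}dimethylsilane
Product: 15 tert-butyl{[(2R,6E,10E)-13-(furan-3-yl)-6,10-dimethyltrideca-6,10-dien-2-yl]oxy}dimethylsilane, via Grignard reagent 14 (not isolated)
Conditions: 13, Mg, THF, 0 °C; then 11, Li2CuCl4 (5 mol%), THF, 0 °C
Reagents that add atoms: none
Why: Copper-catalysed coupling of a 3-furylmethyl Grignard reagent with a geranyl-type chloride (Kochi–Schlosser type) is an established head-to-tail entry to 3-alkylfurans and takes place at the primary α-carbon because the γ-carbon is fully substituted.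

Step 11
Reactants: 15 tert-butyl{[(2R,6E,10E)-13-(furan-3-yl)-6,10-dimethyltrideca-6,10-dien-2-yl]oxy}dimethylsilane
Product: 16 (2R,6E,10E)-13-(furan-3-yl)-6,10-dimethyltrideca-6,10-dien-2-ol
Conditions: Bu4NF, THF, rt
Reagents that add atoms: none
Why: Fluoride-driven desilylation frees the secondary alcohol while furan and alkenes are inert.

Step 12
Reactants: 16 (2R,6E,10E)-13-(furan-3-yl)-6,10-dimethyltrideca-6,10-dien-2-ol
Product: 17 3-[(3E,7E,12S)-12-iodo-4,8-dimethyltrideca-3,7-dien-1-yl]furan
Conditions: PPh3, I2 (premixed), N-methylimidazole, CH2Cl2, −10 °C, short reaction time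
Reagents that add atoms: iodine, II
Why: Appel iodination (alkoxyphosphonium, SN2 by iodide) converts the (R)-alcohol into the (S)-iodide with inversion, low temperature and short contact time limiting racemisation by iodide exchange.

Step 13
Reactants: 18 methyl 2-methyl-3-oxobutanoate
Product: 19 methyl (2E)-3-methoxy-2-methylbut-2-enoate
Conditions: HC(OMe)3, H2SO4 (cat.), MeOH, rt
Reagents that add atoms: trimethyl orthoformate, COC(OC)OC
Why: Acid-catalysed ketalisation–elimination with the orthoester gives the enol ether under thermodynamic control, which favours the (E) isomer with methoxy trans to the ester and the C4 methyl cis to it.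

Step 14
Reactants: 19 methyl (2E)-3-methoxy-2-methylbut-2-enoate
Product: 20 methyl (2E)-4-bromo-3-methoxy-2-methylbut-2-enoate
Conditions: NBS, AIBN (cat.), PhCF3, 80 °C
Reagents that add atoms: N-bromosuccinimide, O=C1CCC(=O)N1Br
Why: Wohl–Ziegler radical bromination should take place at the γ-methyl group on the methoxy-bearing carbon, giving the bromomethyl group held cis to the ester.

Step 15
Reactants: 20 methyl (2E)-4-bromo-3-methoxy-2-methylbut-2-enoate
Product: 21 methyl (2E)-3-methoxy-2-methyl-4-oxobut-2-enoate
Conditions: N-methylmorpholine N-oxide, 4 Å MS, MeCN, rt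
Reagents that add atoms: N-methylmorpholine N-oxide, C[N+]1([O-])CCOCC1
Why: Ganem-type amine N-oxide oxidation (SN2 to the alkoxyammonium salt, then elimination) gives the aldehyde at room temperature, avoiding thermal lactonisation of the bromo ester and keeping the alkene geometry.

Step 16
Reactants: 21 methyl (2E)-3-methoxy-2-methyl-4-oxobut-2-enoate
Product: 22 methyl (2E)-3-methoxy-2-methylpent-2-en-4-ynoate
Conditions: dimethyl (1-diazo-2-oxopropyl)phosphonate, K2CO3, MeOH, 0 °C to rt
Reagents that add atoms: dimethyl (1-diazo-2-oxopropyl)phosphonate (Ohira–Bestmann reagent), COP(=O)(OC)C(=[N+]=[N-])C(C)=O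
Why: Seyferth–Gilbert homologation in the Ohira–Bestmann variant turns the aldehyde into the terminal alkyne under mild carbonate conditions that do not affect the tetrasubstituted enol ether.

Step 17
Reactants: 22 methyl (2E)-3-methoxy-2-methylpent-2-en-4-ynoate
Product: 23 (2E)-3-methoxy-2-methylpent-2-en-4-ynoic acid
Conditions: LiOH, THF/MeOH/H2O, 40 °C; then 1 M HCl to pH 2
Reagents that add atoms: lithium hydroxide (hydroxide oxygen), [Li+].[OH-]
Why: Saponification of the vinylogous carbonate ester needs only mild warming and gives the acid whose carboxyl group is cis to the alkyne.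

Step 18
Reactants: 23 (2E)-3-methoxy-2-methylpent-2-en-4-ynoic acid
Product: 24 (5E)-5-(iodomethylidene)-4-methoxy-3-methylfuran-2(5H)-one
Conditions: I2, NaHCO3, MeCN, rt, dark; Na2S2O3 work-up
Reagents that add atoms: iodine, II
Why: Iodolactonisation, in which the carboxylate adds 5-exo-dig to the internal carbon of the iodonium-activated terminal alkyne anti to iodine, closes the furanone ring and leaves iodine trans to the ring oxygen, i.e. the (E) iodomethylidene.

Step 19
Reactants: 24 (5E)-5-(iodomethylidene)-4-methoxy-3-methylfuran-2(5H)-one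
Product: 25 (5E)-4-hydroxy-5-(iodomethylidene)-3-methylfuran-2(5H)-one
Conditions: BBr3, CH2Cl2, −78 to −20 °C; aqueous work-up
Reagents that add atoms: none
Why: Lewis acid ether cleavage, in which BBr3 binds the lactone carbonyl and bromide removes the methyl group of the vinylogous ester by SN2 at low temperature, should spare the vinylic iodide and its geometry.

Step 20
Reactants: 25 (5E)-4-hydroxy-5-(iodomethylidene)-3-methylfuran-2(5H)-one, 26 15-methylhexadecanoic acid
Product: 28 (2E)-2-(iodomethylidene)-4-methyl-5-oxo-2,5-dihydrofuran-3-yl 15-methylhexadecanoate, via acid chloride 27 (not isolated)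
Conditions: 26, (COCl)2, DMF (cat.), CH2Cl2, 0 °C to rt, evaporate; then 25, iPr2NEt, CH2Cl2, −20 °C
Reagents that add atoms: none
Why: O-Acylation of the tetronic acid with the acid chloride made by the Vilsmeier-catalysed oxalyl chloride method gives the enol ester, C-acylation being ruled out by the methyl group on C3.

Step 21
Reactants: 17 3-[(3E,7E,12S)-12-iodo-4,8-dimethyltrideca-3,7-dien-1-yl]furan, 28 (2E)-2-(iodomethylidene)-4-methyl-5-oxo-2,5-dihydrofuran-3-yl 15-methylhexadecanoate
Product: 31 (2E)-2-[(2S,6E,10E)-13-(furan-3-yl)-2,6,10-trimethyltrideca-6,10-dien-1-ylidene]-4-methyl-5-oxo-2,5-dihydrofuran-3-yl 15-methylhexadecanoate, via alkyllithium 29 (not isolated), via alkylzinc 30 (not isolated)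
Conditions: 17 (1.7 equiv) added to tBuLi (2.2 equiv per 17), pentane/Et2O 3:2, −100 °C; Me3SiCH2ZnBr·LiBr, −100 to −30 °C; then 28 (1.0 equiv), [Pd(μ-I)(PtBu3)]2 (3 mol%), toluene, −25 °C, dark; aq. NH4Cl
Reagents that add atoms: none
Why: Iodine–lithium exchange on the (S)-iodide at −100 °C gives alkyllithium 29 with retention, transmetalation to the mixed dialkylzinc 30 (non-transferable Me3SiCH2 group) fixes the configuration, and a Negishi cycle follows: oxidative addition of the vinylic C–I bond of 28 to zerovalent palladium (released from the monovalent palladium dimer), transmetalation of the secondary alkyl group with retention at carbon, and fast reductive elimination promoted by PtBu3. The closest known reaction type is the stereoretentive palladium-catalysed Negishi coupling of configurationally defined secondary alkylzinc reagents with alkenyl iodides. No ring is closed in this step; the furanone ring and the furan are already in place. No new stereocentre is created: the (S) centre is carried over from the (R)-alcohol by one inversion (step 12) and three retentive events, and the (E) exocyclic alkene is carried over from the anti-iodolactonisation because oxidative addition and reductive elimination keep alkene geometry. The step needs retention at the carbon–zinc centre, retention of the (E) geometry, no 5-exo closure of alkyllithium 29 onto its trisubstituted C6=C7 alkene, no β-hydride chain walking and no attack on the enol ester or lactone; these should be secured by the −100 °C exchange with immediate transmetalation to zinc, the mild mixed zinc reagent, the bulky electron-rich phosphine, and the placement of iodine on the single vinylic CH carbon trans to the ring oxygen.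

**Compound list**

1 | (R)-butane-1,3-diol | C[C@@H](O)CCO | starting material
2 | (R)-3-hydroxybutyl 4-methylbenzenesulfonate | C[C@@H](O)CCOS(=O)(=O)c1ccc(C)cc1 | intermediate
3 | (R)-3-[(tert-butyldimethylsilyl)oxy]butyl 4-methylbenzenesulfonate | C[C@@H](O[Si](C)(C)C(C)(C)C)CCOS(=O)(=O)c1ccc(C)cc1 | intermediate
4 | (R)-(4-bromobutan-2-yloxy)(tert-butyl)dimethylsilane | C[C@@H](O[Si](C)(C)C(C)(C)C)CCBr | intermediate
5 | geranyl acetate, (2E)-3,7-dimethylocta-2,6-dien-1-yl acetate | CC(C)=CCC/C(C)=C/COC(C)=O | starting material
6 | (2E,6E)-8-hydroxy-3,7-dimethylocta-2,6-dien-1-yl acetate | OC/C(C)=C/CC/C(C)=C/COC(C)=O | intermediate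
7 | (2E,6E)-8-bromo-3,7-dimethylocta-2,6-dien-1-yl acetate | BrC/C(C)=C/CC/C(C)=C/COC(C)=O | intermediate
8 | (R)-{3-[(tert-butyldimethylsilyl)oxy]butyl}magnesium bromide | C[C@@H](O[Si](C)(C)C(C)(C)C)CC[Mg]Br | intermediate
9 | (2E,6E,11R)-11-[(tert-butyldimethylsilyl)oxy]-3,7-dimethyldodeca-2,6-dien-1-yl acetate | C[C@@H](O[Si](C)(C)C(C)(C)C)CCC/C(C)=C/CC/C(C)=C/COC(C)=O | intermediate
10 | (2E,6E,11R)-11-[(tert-butyldimethylsilyl)oxy]-3,7-dimethyldodeca-2,6-dien-1-ol | C[C@@H](O[Si](C)(C)C(C)(C)C)CCC/C(C)=C/CC/C(C)=C/CO | intermediate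
11 | tert-butyl{[(2R,6E,10E)-12-chloro-6,10-dimethyldodeca-6,10-dien-2-yl]oxy}dimethylsilane | C[C@@H](O[Si](C)(C)C(C)(C)C)CCC/C(C)=C/CC/C(C)=C/CCl | intermediate
12 | furan-3-ylmethanol | OCc1ccoc1 | starting material
13 | 3-(chloromethyl)furan | ClCc1ccoc1 | intermediate
14 | (furan-3-ylmethyl)magnesium chloride | Cl[Mg]Cc1ccoc1 | intermediate
15 | tert-butyl{[(2R,6E,10E)-13-(furan-3-yl)-6,10-dimethyltrideca-6,10-dien-2-yl]oxy}dimethylsilane | C[C@@H](O[Si](C)(C)C(C)(C)C)CCC/C(C)=C/CC/C(C)=C/CCc1ccoc1 | intermediate
16 | (2R,6E,10E)-13-(furan-3-yl)-6,10-dimethyltrideca-6,10-dien-2-ol | C[C@@H](O)CCC/C(C)=C/CC/C(C)=C/CCc1ccoc1 | intermediate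
17 | 3-[(3E,7E,12S)-12-iodo-4,8-dimethyltrideca-3,7-dien-1-yl]furan | C[C@H](I)CCC/C(C)=C/CC/C(C)=C/CCc1ccoc1 | intermediate
18 | methyl 2-methyl-3-oxobutanoate | CC(=O)C(C)C(=O)OC | starting material
19 | methyl (2E)-3-methoxy-2-methylbut-2-enoate | C/C(OC)=C(C)\C(=O)OC | intermediate
20 | methyl (2E)-4-bromo-3-methoxy-2-methylbut-2-enoate | BrC/C(OC)=C(C)\C(=O)OC | intermediate
21 | methyl (2E)-3-methoxy-2-methyl-4-oxobut-2-enoate | O=C/C(OC)=C(C)\C(=O)OC | intermediate
22 | methyl (2E)-3-methoxy-2-methylpent-2-en-4-ynoate | C#C/C(OC)=C(C)\C(=O)OC | intermediate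
23 | (2E)-3-methoxy-2-methylpent-2-en-4-ynoic acid | C#C/C(OC)=C(C)\C(O)=O | intermediate
24 | (5E)-5-(iodomethylidene)-4-methoxy-3-methylfuran-2(5H)-one | CC1=C(OC)/C(=C\I)OC1=O | intermediate
25 | (5E)-4-hydroxy-5-(iodomethylidene)-3-methylfuran-2(5H)-one | CC1=C(O)/C(=C\I)OC1=O | intermediate
26 | 15-methylhexadecanoic acid | OC(=O)CCCCCCCCCCCCCC(C)C | starting material
27 | 15-methylhexadecanoyl chloride | ClC(=O)CCCCCCCCCCCCCC(C)C | intermediate
28 | (2E)-2-(iodomethylidene)-4-methyl-5-oxo-2,5-dihydrofuran-3-yl 15-methylhexadecanoate | CC1=C(OC(=O)CCCCCCCCCCCCCC(C)C)/C(=C\I)OC1=O | intermediate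
29 | [(2S,6E,10E)-13-(furan-3-yl)-6,10-dimethyltrideca-6,10-dien-2-yl]lithium | [Li][C@@H](C)CCC/C(C)=C/CC/C(C)=C/CCc1ccoc1 | intermediate
30 | [(2S,6E,10E)-13-(furan-3-yl)-6,10-dimethyltrideca-6,10-dien-2-yl][(trimethylsilyl)methyl]zinc | C[Si](C)(C)C[Zn][C@@H](C)CCC/C(C)=C/CC/C(C)=C/CCc1ccoc1 | intermediate
31 | (2E)-2-[(2S,6E,10E)-13-(furan-3-yl)-2,6,10-trimethyltrideca-6,10-dien-1-ylidene]-4-methyl-5-oxo-2,5-dihydrofuran-3-yl 15-methylhexadecanoate | CC1=C(OC(=O)CCCCCCCCCCCCCC(C)C)/C(=C\[C@@H](C)CCC/C(C)=C/CC/C(C)=C/CCc2ccoc2)OC1=O | target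

**Step count and risks**

Total step count: 21.
Longest linear sequence: 10 steps (steps 1, 2, 3, 6, 7, 8, 10, 11, 12 and 21 from (R)-butane-1,3-diol). The branch from geranyl acetate (steps 4, 5, 6, 7, 8, 10, 11, 12 and 21) and the branch from methyl 2-methyl-3-oxobutanoate (steps 13 to 21) each run to 9 steps.

Three steps most likely to fail:

1. Step 21. What may go wrong: transfer of the acyl group from the enol ester (a vinylogous mixed anhydride) to the organozinc or insertion of palladium into its acyl–oxygen bond, together with drift of the (E) alkene towards (Z) at the vinylpalladium stage of the electron-poor acyloxy dienone. Fallback, in which the enol ester is installed only after the coupling: it sets out from 25, which is treated with MOMCl and iPr2NEt in CH2Cl2 at 0 °C to give the acetal (5E)-5-(iodomethylidene)-4-(methoxymethoxy)-3-methylfuran-2(5H)-one F1. F1 is coupled under the step 21 conditions with alkylzinc 30 (made from 17 as before) to give (5E)-5-[(2S,6E,10E)-13-(furan-3-yl)-2,6,10-trimethyltrideca-6,10-dien-1-ylidene]-4-(methoxymethoxy)-3-methylfuran-2(5H)-one F2. Dilute HCl in THF/MeOH at 0 °C then cleaves the acetal to the free tetronic acid (5E)-5-[(2S,6E,10E)-13-(furan-3-yl)-2,6,10-trimethyltrideca-6,10-dien-1-ylidene]-4-hydroxy-3-methylfuran-2(5H)-one F3. Acylation of F3 with acid chloride 27 (from 26) and iPr2NEt at −20 °C comes back to the route at 31.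

2. Step 19. What may go wrong: addition–elimination of bromide at the iodine-bearing vinylic carbon of the boron-activated lactone, which exchanges the halogen and equilibrates (E) to (Z), or opening of the enol lactone. Fallback, in which demethylation is moved behind the coupling and made nucleophilic instead of Lewis acidic: it sets out from 24, which is coupled directly with alkylzinc 30 under the step 21 conditions to give the methyl ether (5E)-5-[(2S,6E,10E)-13-(furan-3-yl)-2,6,10-trimethyltrideca-6,10-dien-1-ylidene]-4-methoxy-3-methylfuran-2(5H)-one F4. LiCl in DMF at 80 °C removes the methyl group by SN2 and gives lithium (2E)-2-[(2S,6E,10E)-13-(furan-3-yl)-2,6,10-trimethyltrideca-6,10-dien-1-ylidene]-4-methyl-5-oxo-2,5-dihydrofuran-3-olate F5, which is acylated in the same flask with 27 and comes back to the route at 31.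

3. Step 6. What may go wrong: competing SN2' attack at the γ-carbon of the 2-methylallyl bromide and attack of the Grignard reagent on the allylic acetate, either at its carbonyl group or with acetate as leaving group. Fallback by sulfone alkylation: it sets out from 4, which with PhSO2Na in DMF at 60 °C gives tert-butyldimethyl{[(2R)-4-(phenylsulfonyl)butan-2-yl]oxy}silane F6. Deprotonation of F6 with nBuLi in THF at −78 °C and alkylation with bromide 7, which can only occur by SN2 at the primary carbon, gives (2E,6E,11R)-11-[(tert-butyldimethylsilyl)oxy]-3,7-dimethyl-9-(phenylsulfonyl)dodeca-2,6-dien-1-yl acetate F7 as a mixture of epimers at the sulfonyl carbon. Reductive desulfonylation with 6% Na/Hg and Na2HPO4 in MeOH/THF at −20 °C comes back to the route at 9.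

Further compounds
F1 | step 21 | (5E)-5-(iodomethylidene)-4-(methoxymethoxy)-3-methylfuran-2(5H)-one | CC1=C(OCOC)/C(=C\I)OC1=O
F2 | step 21 | (5E)-5-[(2S,6E,10E)-13-(furan-3-yl)-2,6,10-trimethyltrideca-6,10-dien-1-ylidene]-4-(methoxymethoxy)-3-methylfuran-2(5H)-one | CC1=C(OCOC)/C(=C\[C@@H](C)CCC/C(C)=C/CC/C(C)=C/CCc2ccoc2)OC1=O
F3 | step 21 | (5E)-5-[(2S,6E,10E)-13-(furan-3-yl)-2,6,10-trimethyltrideca-6,10-dien-1-ylidene]-4-hydroxy-3-methylfuran-2(5H)-one | CC1=C(O)/C(=C\[C@@H](C)CCC/C(C)=C/CC/C(C)=C/CCc2ccoc2)OC1=O
F4 | step 19 | (5E)-5-[(2S,6E,10E)-13-(furan-3-yl)-2,6,10-trimethyltrideca-6,10-dien-1-ylidene]-4-methoxy-3-methylfuran-2(5H)-one | CC1=C(OC)/C(=C\[C@@H](C)CCC/C(C)=C/CC/C(C)=C/CCc2ccoc2)OC1=O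
F5 | step 19 | lithium (2E)-2-[(2S,6E,10E)-13-(furan-3-yl)-2,6,10-trimethyltrideca-6,10-dien-1-ylidene]-4-methyl-5-oxo-2,5-dihydrofuran-3-olate | [Li+].CC1=C([O-])/C(=C\[C@@H](C)CCC/C(C)=C/CC/C(C)=C/CCc2ccoc2)OC1=O
F6 | step 6 | tert-butyldimethyl{[(2R)-4-(phenylsulfonyl)butan-2-yl]oxy}silane | C[C@@H](O[Si](C)(C)C(C)(C)C)CCS(=O)(=O)c1ccccc1
F7 | step 6 | (2E,6E,11R)-11-[(tert-butyldimethylsilyl)oxy]-3,7-dimethyl-9-(phenylsulfonyl)dodeca-2,6-dien-1-yl acetate | C[C@@H](O[Si](C)(C)C(C)(C)C)CC(S(=O)(=O)c1ccccc1)C/C(C)=C/CC/C(C)=C/COC(C)=O
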